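The target is an 8-O-4′ neolignan in which C8 is bonded at once to the ether oxygen of ring B (4-allyl-2,6-dimethoxyphenyl), to the carbinol carbon C7 attached to ring A (4-hydroxy-3,5-dimethoxyphenyl) and to C9. Disconnecting both the C8–O and the C7–C8 bond turns C8 into a carbene carbon flanked by a C9 ester. One rhodium-catalysed operation then joins the ring B phenol, ethyl diazoacetate and the ring A aldehyde and sets both stereocentres (C7, C8) under a chiral Brønsted acid. The three precursors are the free phenol, the diazo ester and syringaldehyde masked as its electron-poor pivalate; hydride reduction finishes the synthesis.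

Key step: step 2

Assumption: the sense of induction of the binaphthyl hydrogen phosphate with this substrate pair cannot be predicted with certainty; the acid is taken to be of the required handedness, and the first run would settle the choice.

Remark on configuration: the target is (7R,8S), the erythro (anti) series. In ester 7 the same spatial arrangement is (2R,3R), because the ester carbon outranks C7 at C8.

Step 1
Reactants: 1 syringaldehyde (4-hydroxy-3,5-dimethoxybenzaldehyde)
Product: 2 4-formyl-2,6-dimethoxyphenyl pivalate
Conditions: tBuCOCl (1.3 equiv), Et3N (2 equiv), 4-(dimethylamino)pyridine (0.1 equiv), CH2Cl2, 0 °C to rt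
Reagents that add atoms: pivaloyl chloride, CC(C)(C)C(Cl)=O
Why: Base-mediated O-acylation of a phenol (nucleophilic acyl substitution through the N-pivaloylpyridinium ion), which leaves the aldehyde untouched and creates no stereocentre.

Step 2
Reactants: 2 4-formyl-2,6-dimethoxyphenyl pivalate; 3 4-allyl-2,6-dimethoxyphenol; 4 ethyl diazoacetate
Product: 7 ethyl (2R,3R)-2-(4-allyl-2,6-dimethoxyphenoxy)-3-hydroxy-3-[3,5-dimethoxy-4-(pivaloyloxy)phenyl]propanoate, via carbenoid Rh2(OAc)4(=CHCO2Et) 5 (not isolated), via protic oxonium ylide 6 (not isolated)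
Conditions: Rh2(OAc)4 (2 mol %), 3,3'-bis(2,4,6-triisopropylphenyl)-1,1'-binaphthalene-2,2'-diyl hydrogen phosphate (10 mol %, using the enantiomer that gives the (2R,3R)-ester), 4 Å molecular sieves, CH2Cl2, 0 °C; 2 (2 equiv), 3 (1 equiv), 4 (1.2 equiv) added over 3 h by syringe pump
Reagents that add atoms: none
Why: Proposed new method: Rh2(OAc)4 expels N2 from 4 to give the electrophilic divalent rhodium carbenoid 5, which the phenolic oxygen of 3 (the best donor present, ahead of the allyl π bond and the aldehyde oxygen) captures to give the protic oxonium ylide 6, in equilibrium with its ester enol. Before the 1,2-proton shift can complete a plain O–H insertion, this nucleophile attacks through C8 the formyl carbon of 2, which is activated by hydrogen bonding to the phosphoric acid, and proton transfer releases 7 with the C8–O and C7–C8 bonds formed and no ring closed. The closest known reaction type is the Rh2(OAc)4/chiral Brønsted acid co-catalysed aldol- and Mannich-type interception of alcohol-derived oxonium ylides of aryl diazoacetates; untested here are an acceptor-only diazoacetate and a hindered phenol as the O–H partner. Both new stereocentres are set by the catalyst in the C–C bond-forming event: the phosphoryl oxygen holds the enol O–H and the acidic P–OH holds the aldehyde oxygen, so the carbonyl oxygen sits gauche to C9 and ring A turns away from the bulky aryloxy group, which should lead to the anti (2R,3R) isomer, while the 3,3'-aryl walls of the acid expose one face of each partner. The step needs O–H capture to beat cyclopropanation of the allyl group and trapping to beat the proton shift; this is meant to be secured by the pivalate (it leaves ring B as the only O–H donor and makes the aldehyde electron-poor, with acyloxy para and two methoxy groups meta to CHO), by the excess of 2 and by the slow addition of 4.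

Step 3
Reactants: 7 ethyl (2R,3R)-2-(4-allyl-2,6-dimethoxyphenoxy)-3-hydroxy-3-[3,5-dimethoxy-4-(pivaloyloxy)phenyl]propanoate
Product: 8 (1R,2S)-2-(4-allyl-2,6-dimethoxyphenoxy)-1-(4-hydroxy-3,5-dimethoxyphenyl)propane-1,3-diol, the (7R,8S) target
Conditions: LiAlH4 (3 equiv), THF, 0 °C to rt; then EtOAc, aq. potassium sodium tartrate
Reagents that add atoms: none
Why: LiAlH4 reduction of the ester to the C9 primary alcohol with reductive cleavage of the aryl pivalate in the same pot, a standard finish for β-hydroxy α-aryloxy esters that leaves the isolated alkene, C7 and C8 untouched.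

Compound list
1 | syringaldehyde (4-hydroxy-3,5-dimethoxybenzaldehyde) | COc1cc(C=O)cc(OC)c1O | starting material
2 | 4-formyl-2,6-dimethoxyphenyl pivalate | CC(C)(C)C(=O)Oc1c(OC)cc(C=O)cc1OC | intermediate
3 | 4-allyl-2,6-dimethoxyphenol | C=CCc1cc(OC)c(O)c(OC)c1 | starting material
4 | ethyl diazoacetate | CCOC(=O)C=[N+]=[N-] | starting material
5 | carbenoid Rh2(OAc)4(=CHCO2Et), not isolated | CCOC(=O)C=[Rh+2].[Rh+2].CC(=O)[O-].CC(=O)[O-].CC(=O)[O-].CC(=O)[O-] | intermediate
6 | protic oxonium ylide from 3 and the carbene carbon (in equilibrium with its ester enol), not isolated | C=CCc1cc(OC)c([OH+][CH-]C(=O)OCC)c(OC)c1 | intermediate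
7 | ethyl (2R,3R)-2-(4-allyl-2,6-dimethoxyphenoxy)-3-hydroxy-3-[3,5-dimethoxy-4-(pivaloyloxy)phenyl]propanoate | C=CCc1cc(OC)c(O[C@@H](C(=O)OCC)[C@H](O)c2cc(OC)c(OC(=O)C(C)(C)C)c(OC)c2)c(OC)c1 | intermediate
8 | (1R,2S)-2-(4-allyl-2,6-dimethoxyphenoxy)-1-(4-hydroxy-3,5-dimethoxyphenyl)propane-1,3-diol | C=CCc1cc(OC)c(O[C@@H](CO)[C@H](O)c2cc(OC)c(O)c(OC)c2)c(OC)c1 | target

Total step count: 3
Longest linear sequence: 3 steps (1 to 2 to 7 to 8)

Steps most likely to fail

1. Step 2. The 1,2-proton shift of ylide 6, or ketonisation of its enol, may outrun addition to the aldehyde, so that only formal O–H insertion occurs. The acid-bridged addition may also show poor facial or anti/syn selectivity. The fallback is a stepwise aldol with resolution, all known chemistry. Setting out from 3, Williamson alkylation with ethyl bromoacetate (K2CO3, acetone, reflux) should give ethyl 2-(4-allyl-2,6-dimethoxyphenoxy)acetate F1. This is also the compound the unwanted proton shift delivers, so material from failed runs can be pooled. LiN(iPr)2 in THF at −78 °C should convert it into its lithium ester enolate F2. Aldol addition of F2 to 2 should give both racemic diastereomers, from which the anti racemate rac-ethyl (2R,3R)-2-(4-allyl-2,6-dimethoxyphenoxy)-3-hydroxy-3-[3,5-dimethoxy-4-(pivaloyloxy)phenyl]propanoate F3 is separated by chromatography. Preparative HPLC on a cellulose tris(3,5-dimethylphenylcarbamate) phase would then separate the enantiomers and return the route at 7.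

2. Step 3. After deprotonation of the C7 hydroxyl, retro-aldol cleavage of the C7–C8 bond or enolisation at C8 may compete with hydride delivery to the ester. Slow cleavage of the hindered pivalate would lengthen the exposure. The fallback removes the alkoxide by protection. Setting out from 7, silylation (tBuMe2SiOTf, 2,6-lutidine, CH2Cl2, 0 °C) should give ethyl (2R,3R)-2-(4-allyl-2,6-dimethoxyphenoxy)-3-[(tert-butyldimethylsilyl)oxy]-3-[3,5-dimethoxy-4-(pivaloyloxy)phenyl]propanoate F4. LiAlH4 in THF should then reduce the ester and cleave the pivalate to give (2S,3R)-2-(4-allyl-2,6-dimethoxyphenoxy)-3-[(tert-butyldimethylsilyl)oxy]-3-(4-hydroxy-3,5-dimethoxyphenyl)propan-1-ol F5; a silyl shift to O9 would be harmless. Bu4NF buffered with AcOH in THF should release the diol and rejoin the route at 8.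

3. Step 1. Acyl transfer to the doubly ortho-substituted, formyl-deactivated phenoxide may stall with the bulky pivaloyl group. The fallback changes the masking group. Setting out from 1, acetylation (Ac2O, pyridine, rt) should give 4-formyl-2,6-dimethoxyphenyl acetate F6, which has a small acyl group and similar electron withdrawal. Used with 3 and 4 under the conditions of step 2, it would pass through 5 and 6 to ethyl (2R,3R)-3-(4-acetoxy-3,5-dimethoxyphenyl)-2-(4-allyl-2,6-dimethoxyphenoxy)-3-hydroxypropanoate F7. LiAlH4 as in step 3 would reduce the ester and the acetate alike and rejoin the route at 8.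

Further compounds
F1 | step 2 | ethyl 2-(4-allyl-2,6-dimethoxyphenoxy)acetate | CCOC(=O)COc1c(OC)cc(CC=C)cc1OC
F2 | step 2 | lithium enolate of ethyl 2-(4-allyl-2,6-dimethoxyphenoxy)acetate | [Li+].CCOC([O-])=COc1c(OC)cc(CC=C)cc1OC
F3 | step 2 | rac-ethyl (2R,3R)-2-(4-allyl-2,6-dimethoxyphenoxy)-3-hydroxy-3-[3,5-dimethoxy-4-(pivaloyloxy)phenyl]propanoate (racemic anti adduct, one enantiomer drawn) | C=CCc1cc(OC)c(O[C@@H](C(=O)OCC)[C@H](O)c2cc(OC)c(OC(=O)C(C)(C)C)c(OC)c2)c(OC)c1
F4 | step 3 | ethyl (2R,3R)-2-(4-allyl-2,6-dimethoxyphenoxy)-3-[(tert-butyldimethylsilyl)oxy]-3-[3,5-dimethoxy-4-(pivaloyloxy)phenyl]propanoate | C=CCc1cc(OC)c(O[C@@H](C(=O)OCC)[C@H](O[Si](C)(C)C(C)(C)C)c2cc(OC)c(OC(=O)C(C)(C)C)c(OC)c2)c(OC)c1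
F5 | step 3 | (2S,3R)-2-(4-allyl-2,6-dimethoxyphenoxy)-3-[(tert-butyldimethylsilyl)oxy]-3-(4-hydroxy-3,5-dimethoxyphenyl)propan-1-ol | C=CCc1cc(OC)c(O[C@@H](CO)[C@H](O[Si](C)(C)C(C)(C)C)c2cc(OC)c(O)c(OC)c2)c(OC)c1
F6 | step 1 | 4-formyl-2,6-dimethoxyphenyl acetate | CC(=O)Oc1c(OC)cc(C=O)cc1OC
F7 | step 1 | ethyl (2R,3R)-3-(4-acetoxy-3,5-dimethoxyphenyl)-2-(4-allyl-2,6-dimethoxyphenoxy)-3-hydroxypropanoate | C=CCc1cc(OC)c(O[C@@H](C(=O)OCC)[C@H](O)c2cc(OC)c(OC(C)=O)c(OC)c2)c(OC)c1
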